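## Retrosynthetic overview

1. **Numbering and feature.** C1 = CO2H, C2 = CH2, C3–C6 = the four carbons of the 1,2-dioxane (ring A, C3–O–O–C6), C7 = CH2, C8 = CH(CH3), C9–C17 = (CH2)9, then phenyl. C3 and C6 are the 1,4-related oxygen-bearing carbons of ring A. The methyl-bearing C4 (S) and C8 (R) each sit one CH2 from C6 and have the same spatial sense. With C3 and C9 read as CHO and C6 as C=O, the segment C3–C9 is therefore the C2-symmetric (2S,6S)-2,6-dimethyl-4-oxoheptanedial; the R/S change at C8 is only a CIP priority effect.
2. **Last cuts.** C2–C3 is made by a silyl ketene acetal on a C3 peroxycarbenium ion, and C6–CH3 by Me3Al on a C6 peroxycarbenium ion. Both enter axially on the chair fixed by the equatorial C4 methyl group, which leads back to a 3,6-dimethoxy-1,2-dioxane.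
3. **Ring order.** Ring A is the only ring made. It is closed by bridging the C3 aldehyde and the C6 ketone of a γ-keto aldehyde with one H2O2 unit (two C–O bonds). The phenyl ring is bought.
4. **Side chain.** C9=C10 comes from a mono-Wittig reaction on one of two homotopic aldehydes, followed by hydrogenation; this cut removes the 8-phenyloctyl chain.
5. **Core.** C4–C5 and C7–C8 are cut together. Two propanal α-carbons are joined to the two CH2 arms of 1,3-dibromoacetone by enamine/photoredox radical alkylation.

Key step: step 1

Assumption: the sense of induction follows the accepted enamine model of this catalyst family, in which the (2R,5S) catalyst leaves the Si face open and gives R for the priority order CHO > CH2C(O) > CH3; the (2S,5R) enantiomer is therefore specified.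

## Route

Step 1
Reactants: 1 propanal; 2 1,3-dibromoacetone
Product: 4 (2S,6S)-2,6-dimethyl-4-oxoheptanedial, via bromo keto aldehyde 3 (not isolated)
Conditions: 1 (6 equiv), (2S,5R)-2-tert-butyl-3,5-dimethylimidazolidin-4-one·TfOH (40 mol %), Ru(bpy)3Cl2 (1 mol %), 2,6-lutidine (4 equiv), degassed DMF, blue LED or fluorescent lamp, 15–23 °C
Reagents that add atoms: none
Why: Proposed new method: propanal and the imidazolidinone form an E-enamine, the reduced photocatalyst [Ru(bpy)3]+ passes one electron to a C–Br bond of 2, the electrophilic α-keto radical adds to the enamine, and oxidation of the resulting α-amino radical by photoexcited [Ru(bpy)3]2+ followed by iminium hydrolysis releases 3, whose second bromomethyl arm runs through the same cycle to give 4. The closest known reaction type is the enamine/photoredox co-catalysed enantioselective α-alkylation of aldehydes with bromomethyl ketones and bromomalonates, established for one C–Br bond per substrate, so the new element is its use twice, in two directions, on a 1,3-dihalo ketone. The bonds C4–C5 and C7–C8 each join two carbons that are both α to a carbonyl group, a pairing that polar enolate chemistry serves poorly and the radical/enamine pairing serves well; no ring is closed. C4 and C8 are both set by the catalyst: its tert-butyl group turns the enamine double bond towards C5 of the imidazolidinone and the methyl group there covers one face, so the (2S,5R) enantiomer should leave the Re face open and give S at each centre. The step needs enantiofacial selectivity twice, and because the two additions are independent most of the minor-face error should end in the separable meso (2R,6S) isomer, which enriches the C2-symmetric product. It also needs the products to stay out of the enamine cycle, which their α-branching secures, and capture of the second radical to outrun hydrogen abstraction from the aldehyde C–H of 3, which the excess of propanal favours.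

Step 2
Reactants: 5 (8-bromooctyl)benzene
Product: 6 triphenyl(8-phenyloctyl)phosphonium bromide
Conditions: PPh3 (1.05 equiv), MeCN, reflux
Reagents that add atoms: triphenylphosphine, c1ccc(cc1)P(c1ccccc1)c1ccccc1
Why: Quaternisation of triphenylphosphine by an unhindered primary alkyl bromide is a routine bimolecular substitution, and no stereocentre is involved.

Step 3
Reactants: 6 triphenyl(8-phenyloctyl)phosphonium bromide; 4 (2S,6S)-2,6-dimethyl-4-oxoheptanedial
Product: 8 (2S,6S,7Z)-2,6-dimethyl-4-oxo-15-phenylpentadec-7-enal, via phosphonium ylide 7 (not isolated)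
Conditions: 6, NaHMDS (0.95 equiv), THF, 0 °C; cannulated slowly into 4 (2 equiv), THF, −78 → −20 °C
Reagents that add atoms: none
Why: In this Wittig olefination a non-stabilised ylide adds to an aldehyde much faster than to the dialkyl ketone and, at −78 °C with inverse addition, faster than it deprotonates; since the two CHO groups of C2-symmetric 4 are homotopic either end gives the same mono-olefin, the recoverable excess of 4 holds back double olefination, the alkene geometry is of no consequence, and C4 and C8 are not touched.

Step 4
Reactants: 8 (2S,6S,7Z)-2,6-dimethyl-4-oxo-15-phenylpentadec-7-enal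
Product: 9 (2S,6R)-2,6-dimethyl-4-oxo-15-phenylpentadecanal
Conditions: H2 (1 atm), 5% Pt/C, EtOAc, rt, stopped at one equivalent of uptake
Reagents that add atoms: none
Why: Heterogeneous hydrogenation of a disubstituted alkene is faster than that of aliphatic C=O groups or the arene, and platinum is chosen over palladium because it migrates double bonds less, so the allylic C8 centre should keep its configuration (now R by priority change only); the step is placed here because the later O–O bond would not survive it and a remaining alkene would trap the C6 cation.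

Step 5
Reactants: 9 (2S,6R)-2,6-dimethyl-4-oxo-15-phenylpentadecanal; 10 hydrogen peroxide (dosed as its urea adduct)
Product: 12 (4S)-3,6-dimethoxy-4-methyl-6-[(2R)-2-methyl-11-phenylundecyl]-1,2-dioxane (C3/C6 epimers), via dioxanediol 11 (not isolated)
Conditions: urea·H2O2 (1.5 equiv), Sc(OTf)3 (10 mol %), MeOH, 0 °C → rt
Reagents that add atoms: methanol, CO
Why: Acid-catalysed peroxyketalisation is known for 1,4-dicarbonyl compounds with H2O2 and for ketones with urea·H2O2 in methanol, so H2O2 should bridge C3 and C6 as the six-membered bis-hemiperoxyketal 11 and solvent methanol should exchange both OH groups; C3 and C6 form as mixtures, which is harmless because both are ionised later, and the mild Lewis acid is meant to spare C4 and avoid Paal–Knorr dehydration.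

Step 6
Reactants: 12 (4S)-3,6-dimethoxy-4-methyl-6-[(2R)-2-methyl-11-phenylundecyl]-1,2-dioxane
Product: 13 (4S,6R)-3-methoxy-4,6-dimethyl-6-[(2R)-2-methyl-11-phenylundecyl]-1,2-dioxane (C3 epimers)
Conditions: Me3Al (2.5 equiv, hexanes), CH2Cl2, −78 → −40 °C; aq. potassium sodium tartrate
Reagents that add atoms: trimethylaluminium, C[Al](C)C
Why: Proposed new method: Me3Al binds the more basic exocyclic methoxy oxygen, the ketal carbon C6 ionises to a tertiary peroxycarbenium ion well before the acetal carbon C3, and the aluminate returns a methyl group along the axial trajectory of the half-chair that carries the C4 methyl group pseudo-equatorial (attack on the flipped half-chair would meet that methyl group 1,3-diaxially, and the anomerically preferred axial C3-OMe reinforces the same conformer), which places the new CH3 trans to C4-CH3 and sets 6R; the closest known reaction types are the Lewis-acid substitution of peroxyketals by allylsilanes and silyl enol ethers through peroxycarbenium ions and the axial methylation of cyclic ketals and anomeric leaving groups by Me3Al through oxocarbenium ions, the latter also practised at low temperature on peroxide-bearing trioxanes without loss of the O–O bond.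

Step 7
Reactants: 13 (4S,6R)-3-methoxy-4,6-dimethyl-6-[(2R)-2-methyl-11-phenylundecyl]-1,2-dioxane; 14 tert-butyl[(1-methoxyethenyl)oxy]dimethylsilane
Product: 15 methyl 2-[(3S,4S,6R)-4,6-dimethyl-6-[(2R)-2-methyl-11-phenylundecyl]-1,2-dioxan-3-yl]acetate
Conditions: 14 (2 equiv), TiCl4 (1.1 equiv), CH2Cl2, −78 °C; aq. NaHCO3
Reagents that add atoms: none
Why: Lewis-acid substitution of a cyclic peroxyacetal by a silyl ketene acetal through a peroxycarbenium ion (a Mukaiyama-type reaction known for 3-alkoxy-1,2-dioxolanes and peroxyacetals) applies here, and the C3 cation is held in one half-chair because the flipped form would set C4-CH3 and a C6 alkyl group 1,3-diaxial, so axial attack on the face bearing only the axial C5–H should give the 3,4-cis product, that is 3S.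

Step 8
Reactants: 15 methyl 2-[(3S,4S,6R)-4,6-dimethyl-6-[(2R)-2-methyl-11-phenylundecyl]-1,2-dioxan-3-yl]acetate
Product: 16 2-[(3S,4S,6R)-4,6-dimethyl-6-[(2R)-2-methyl-11-phenylundecyl]-1,2-dioxan-3-yl]acetic acid (target)
Conditions: LiOH·H2O (3 equiv), THF/H2O 3:1, 0 °C; then 1 M HCl to pH 3
Reagents that add atoms: lithium hydroxide, [Li+].[OH-]
Why: Saponification of the methyl ester of a 1,2-dioxane-3-acetate with cold LiOH is established for this class, the dialkyl peroxide is inert to cold aqueous hydroxide, and short contact at 0 °C is meant to keep retro-oxa-Michael opening (which would epimerise C3) and Kornblum–DeLaMare cleavage from starting, so no stereocentre is touched.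

## Compound list

1 | propanal | CCC=O | starting material
2 | 1,3-dibromoacetone | BrCC(=O)CBr | starting material
3 | (2S)-5-bromo-2-methyl-4-oxopentanal (not isolated) | O=C[C@@H](C)CC(=O)CBr | intermediate
4 | (2S,6S)-2,6-dimethyl-4-oxoheptanedial | O=C[C@@H](C)CC(=O)C[C@H](C)C=O | intermediate
5 | (8-bromooctyl)benzene | BrCCCCCCCCc1ccccc1 | starting material
6 | triphenyl(8-phenyloctyl)phosphonium bromide | [Br-].c1ccccc1CCCCCCCC[P+](c1ccccc1)(c1ccccc1)c1ccccc1 | intermediate
7 | triphenyl(8-phenyloctylidene)-λ5-phosphane, the ylide (not isolated) | c1ccccc1CCCCCCCC=P(c1ccccc1)(c1ccccc1)c1ccccc1 | intermediate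
8 | (2S,6S,7Z)-2,6-dimethyl-4-oxo-15-phenylpentadec-7-enal | C[C@H](/C=C\CCCCCCCc1ccccc1)CC(=O)C[C@H](C)C=O | intermediate
9 | (2S,6R)-2,6-dimethyl-4-oxo-15-phenylpentadecanal | C[C@H](CCCCCCCCCc1ccccc1)CC(=O)C[C@H](C)C=O | intermediate
10 | hydrogen peroxide (dosed as its urea adduct) | OO | starting material
11 | (4S)-4-methyl-6-[(2R)-2-methyl-11-phenylundecyl]-1,2-dioxane-3,6-diol, C3/C6 epimers (not isolated) | C[C@H](CCCCCCCCCc1ccccc1)CC1(O)C[C@H](C)C(O)OO1 | intermediate
12 | (4S)-3,6-dimethoxy-4-methyl-6-[(2R)-2-methyl-11-phenylundecyl]-1,2-dioxane, C3/C6 epimers | C[C@H](CCCCCCCCCc1ccccc1)CC1(OC)C[C@H](C)C(OC)OO1 | intermediate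
13 | (4S,6R)-3-methoxy-4,6-dimethyl-6-[(2R)-2-methyl-11-phenylundecyl]-1,2-dioxane, C3 epimers | C[C@H](CCCCCCCCCc1ccccc1)C[C@]1(C)C[C@H](C)C(OC)OO1 | intermediate
14 | tert-butyl[(1-methoxyethenyl)oxy]dimethylsilane | C=C(OC)O[Si](C)(C)C(C)(C)C | starting material
15 | methyl 2-[(3S,4S,6R)-4,6-dimethyl-6-[(2R)-2-methyl-11-phenylundecyl]-1,2-dioxan-3-yl]acetate | C[C@H](CCCCCCCCCc1ccccc1)C[C@]1(C)C[C@H](C)[C@H](CC(=O)OC)OO1 | intermediate
16 | 2-[(3S,4S,6R)-4,6-dimethyl-6-[(2R)-2-methyl-11-phenylundecyl]-1,2-dioxan-3-yl]acetic acid | C[C@H](CCCCCCCCCc1ccccc1)C[C@]1(C)C[C@H](C)[C@H](CC(=O)O)OO1 | target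

## Step count and risks

Total step count: 8. Longest linear sequence: 7 steps (steps 1 and 3–8, or equally steps 2–8).

**Risk 1, step 1 (labelled).**
- What may go wrong: the sequence may stall after the first alkylation. The second α-keto radical may abstract the aldehyde hydrogen of its own chain. The dibromide may alkylate the amine catalyst. Facial selectivity may erode, or the polar dialdehyde may be lost on isolation.
- Fallback: it uses known auxiliary chemistry, keeps the two-directional logic and sets out from 1.
- Condensation with (S)-1-amino-2-(methoxymethyl)pyrrolidine (Et2O, 0 °C → rt) gives propanal SAMP hydrazone F1.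
- Deprotonation (LDA, THF, 0 °C) and alkylation of two equivalents of the azaenolate with purchased 3-bromo-2-(bromomethyl)prop-1-ene (−100 °C → rt) follow. They give the bis-SAMP hydrazone of (2S,6S)-2,6-dimethyl-4-methylideneheptanedial F2, in which the methylidene group masks the ketone. SAMP is the auxiliary known to give S-configured 2-methyl aldehydes.
- Ozonolysis (O3, CH2Cl2, −78 °C; Me2S) cleaves both C=N bonds and the C=CH2 bond in one operation and comes back to the route at 4.

**Risk 2, step 6 (labelled).**
- What may go wrong: Me3Al may attack the O–O bond. The cation may lose a proton to give a cyclic peroxy enol ether. Heterolytic O–O fragmentation, substitution at C3 or poor facial selectivity may intervene.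
- Fallback: it uses known chemistry, brings the C6 methyl carbon in by methylenation, makes the C6–O bond by radical peroxidation, and sets out from 9.
- Double Wittig methylenation (Ph3P=CH2, THF, −78 → 0 °C) gives [(10R,14S)-10,14-dimethyl-12-methylidenehexadec-15-en-1-yl]benzene F3.
- Mukaiyama–Isayama peroxidation uses Co(thd)2 (thd = 2,2,6,6-tetramethylheptane-3,5-dionate), O2 and Et3SiH in 1,2-dichloroethane at rt. It prefers the 1,1-disubstituted alkene, which gives a tertiary radical, and leads to the tertiary triethylsilyl peroxide with a pendant vinyl group F4 as C6 epimers.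
- Ozonolysis of the vinyl group (O3, CH2Cl2, −78 °C; Me2S) gives (2S,6R)-2,4,6-trimethyl-15-phenyl-4-(triethylsilylperoxy)pentadecanal F5.
- Catalytic p-TsOH in MeOH removes the silyl group and closes the hydroperoxide onto the aldehyde as the methyl peroxyacetal.
- Chromatographic removal of the 6S epimer of the methoxy dioxane F6 brings the sequence back to the route at 13.

**Risk 3, step 5.**
- What may go wrong: closure may occur through oxygen instead of peroxide, giving a five-membered bis-acetal. Paal–Knorr dehydration may destroy C4, acid may epimerise C4, or H2O2 may over-add to form geminal bis-hydroperoxides.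
- Fallback: it needs no peroxyketal at all, closes ring A by conjugate addition and sets out from 9.
- Aldehyde-selective Wittig reaction with Ph3P=CHCO2Me (CH2Cl2, rt) gives methyl (2E,4S,8R)-4,8-dimethyl-6-oxo-17-phenylheptadec-2-enoate F7.
- Ketone-selective Takai–Lombardo methylenation (Zn, CH2Br2, TiCl4, THF/CH2Cl2, 0 °C → rt) gives methyl (2E,4S,8R)-4,8-dimethyl-6-methylidene-17-phenylheptadec-2-enoate F8.
- Mukaiyama–Isayama peroxidation (Co(thd)2, O2, Et3SiH) at the electron-rich alkene gives methyl (2E,4S,8R)-4,6,8-trimethyl-17-phenyl-6-(triethylsilylperoxy)heptadec-2-enoate F9.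
- Catalytic HCl in MeOH at 0 °C gives the free tertiary hydroperoxide F10.
- Et2NH in CF3CH2OH closes the ring by intramolecular oxa-Michael addition.
- Separation from the C3/C6 stereoisomers of the ester F11 brings the sequence back to the route at 15. The price is the loss of the substrate-controlled setting of C6 and C3.

## Further compounds

F1 | step 1 | (E)-propanal SAMP hydrazone, (2S)-2-(methoxymethyl)-N-propylidenepyrrolidin-1-amine | CC/C=N/N1CCC[C@H]1COC
F2 | step 1 | bis-SAMP hydrazone of (2S,6S)-2,6-dimethyl-4-methylideneheptanedial | COC[C@@H]1CCCN1/N=C/[C@@H](C)CC(=C)C[C@H](C)/C=N/N1CCC[C@H]1COC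
F3 | step 6 | [(10R,14S)-10,14-dimethyl-12-methylidenehexadec-15-en-1-yl]benzene | C[C@H](CCCCCCCCCc1ccccc1)CC(=C)C[C@H](C)C=C
F4 | step 6 | triethyl{[(3S,7R)-3,5,7-trimethyl-16-phenylhexadec-1-en-5-yl]peroxy}silane, C5 epimers | C[C@H](CCCCCCCCCc1ccccc1)CC(C)(OO[Si](CC)(CC)CC)C[C@H](C)C=C
F5 | step 6 | (2S,6R)-2,4,6-trimethyl-15-phenyl-4-(triethylsilylperoxy)pentadecanal, C4 epimers | C[C@H](CCCCCCCCCc1ccccc1)CC(C)(OO[Si](CC)(CC)CC)C[C@H](C)C=O
F6 | step 6 | (4S,6S)-3-methoxy-4,6-dimethyl-6-[(2R)-2-methyl-11-phenylundecyl]-1,2-dioxane | C[C@H](CCCCCCCCCc1ccccc1)C[C@@]1(C)C[C@H](C)C(OC)OO1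
F7 | step 5 | methyl (2E,4S,8R)-4,8-dimethyl-6-oxo-17-phenylheptadec-2-enoate | C[C@H](CCCCCCCCCc1ccccc1)CC(=O)C[C@H](C)/C=C/C(=O)OC
F8 | step 5 | methyl (2E,4S,8R)-4,8-dimethyl-6-methylidene-17-phenylheptadec-2-enoate | C[C@H](CCCCCCCCCc1ccccc1)CC(=C)C[C@H](C)/C=C/C(=O)OC
F9 | step 5 | methyl (2E,4S,8R)-4,6,8-trimethyl-17-phenyl-6-(triethylsilylperoxy)heptadec-2-enoate, C6 epimers | C[C@H](CCCCCCCCCc1ccccc1)CC(C)(OO[Si](CC)(CC)CC)C[C@H](C)/C=C/C(=O)OC
F10 | step 5 | methyl (2E,4S,8R)-6-hydroperoxy-4,6,8-trimethyl-17-phenylheptadec-2-enoate, C6 epimers | C[C@H](CCCCCCCCCc1ccccc1)CC(C)(OO)C[C@H](C)/C=C/C(=O)OC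
F11 | step 5 | methyl 2-[(4S)-4,6-dimethyl-6-[(2R)-2-methyl-11-phenylundecyl]-1,2-dioxan-3-yl]acetate, C3/C6 stereoisomers of 15 | C[C@H](CCCCCCCCCc1ccccc1)CC1(C)C[C@H](C)C(CC(=O)OC)OO1
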